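**Plan**

- Labdane numbering is used (C11 on C9, C17 on C8, C20 on C10; α is the face opposite C20). The retrosynthesis opens the lactone (ring D) to a 15,16-diol and cuts the spiro ether (ring C) at O–C13. It then cuts C11–C12, C8–C17, the C7–O and C9–O bonds, and finally C9–C10 and C4–C5 together, leaving a geranyl chain joined to acetoacetate at C6–C7.
- Enabling feature: rings A and B form a trans-decalin whose C4 gem-dimethyl, C10 methyl and C5 hydrogen are those of a cyclised geranyl unit. C9 lies between the oxygen-bearing C8 and the one-carbon branch C11, so it is the central carbon of a β-keto ester (C8 ketone, C11 ester carbon) whose enol can end the cation cascade.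
- Forward order: C6–C7 alkylation; rings A and B in one step; C9–OH, C7–OH and the C17 methyl on ring B; ester reduction and C11–C12 coupling with an isoprenol unit; ring C by epoxidation and ether closure; ring D by oxidative lactonisation; the C7 ketone last.
- Stereochemistry: C5 and C10 come from the chiral acid and the chair–chair fold of the E polyene; C9 from oxygenation anti to the C10 methyl; C8 from equatorial methyl delivery to the ketone; C13 from a ligand-controlled epoxidation followed by invertive 5-exo ether closure.

Key step: step 2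

Remark: the antipode of the chiral acid (step 2) and of the bishydroxamic acid ligand (step 9) is taken to be the one that gives the configuration drawn; both antipodes of each are accessible from (R)- or (S)-BINOL and from (R,R)- or (S,S)-cyclohexane-1,2-diamine.

**Route**

Step 1
Reactants: 1 geranyl bromide; 2 methyl acetoacetate
Product: 3 methyl (E)-7,11-dimethyl-3-oxododeca-6,10-dienoate
Conditions: 2, NaH, THF, 0 °C; n-BuLi, 0 °C; then 1, 0 °C to rt; aq. HCl
Reagents that add atoms: none
Why: Acetoacetate dianion alkylation: the doubly deprotonated keto ester attacks the allylic bromide by SN2 through its more basic terminal carbon (C6–C7), the E alkene of 1 is carried over unchanged and no stereocentre is formed.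

Step 2
Reactants: 3 methyl (E)-7,11-dimethyl-3-oxododeca-6,10-dienoate
Product: 4 methyl (1R,4aS,8aS)-5,5,8a-trimethyl-2-oxodecahydronaphthalene-1-carboxylate
Conditions: chiral confined imidodiphosphorimidate Brønsted acid (two 3,3'-diaryl-BINOL phosphoryl units, N-triflyl groups; 5 mol %), (CF3)3COH, 0 °C
Reagents that add atoms: none
Why: Proposed new method: the confined acid protonates C3 of the terminal alkene of 3 held in a chair–chair fold next to the chiral counter-anion, the C4 cation is taken by the C5=C10 alkene and the C10 cation by the enol carbon C9 of the β-keto ester, and loss of the enol proton returns the acid. The closest known reactions are the SnCl4-promoted racemic bicyclisation of this keto ester class and imidodiphosphorimidate-catalysed enantioselective polyene cyclisations ended by a hydroxyl or carboxyl oxygen. Ring A closes 6-endo (C4–C5) and ring B closes 6-endo through the enol (C9–C10). C5 and C10 are set by anti addition across the E alkene in the chair fold, which gives the trans ring fusion; C9 is set by the equatorial place of the ester in the second chair and, being epimerisable through the enol, by thermodynamics; the absolute sense is set by the face of the first protonation inside the catalyst pocket. The step needs site selectivity for the terminal alkene, carbon instead of oxygen capture by the enol, and face selectivity. The more exposed prenyl terminus, the internal alkene being closer to the electron-poor keto ester, the six-atom spacing that puts the enol carbon on the C10 cation, and the confined anion are counted on for these.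

Step 3
Reactants: 4 methyl (1R,4aS,8aS)-5,5,8a-trimethyl-2-oxodecahydronaphthalene-1-carboxylate
Product: 5 9α-hydroxy keto ester (4 with an axial hydroxyl on C9 and the ester 9β)
Conditions: O2 (1 atm), Cs2CO3 (0.2 equiv), P(OEt)3, DMSO, rt
Reagents that add atoms: dioxygen, O=O
Why: Aerobic α-hydroxylation of a β-keto ester enolate with phosphite reduction of the hydroperoxide; the small oxidant should reach the planar C9 from the α face, anti to the adjacent axial C10 methyl, so the new C–O bond is axial (9α) and the ester stays 9β.

Step 4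
Reactants: 5 9α-hydroxy keto ester
Product: 6 7α,9α-dihydroxy keto ester
Conditions: KHMDS (2.2 equiv), THF, −78 °C; 2-(phenylsulfonyl)-3-phenyloxaziridine, −78 °C; AcOH
Reagents that add atoms: 2-(phenylsulfonyl)-3-phenyloxaziridine, O=S(=O)(c1ccccc1)N1OC1c1ccccc1
Why: Oxaziridine hydroxylation of a ketone enolate (Davis oxidation): with C9 quaternary only the C7 enolate can form while the 9-hydroxyl is held as its alkoxide, oxygen should enter axially (7α), and the C7 configuration is of no consequence because C7 ends as the ketone.

Step 5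
Reactants: 6 7α,9α-dihydroxy keto ester
Product: 7 7α,8β,9α-trihydroxy ester (C17 methyl 8α)
Conditions: MeLi, CeCl3, THF, −78 °C; then 6, −78 to −40 °C; dilute aq. HCl
Reagents that add atoms: methyllithium, [Li]C
Why: Organocerium 1,2-addition: the weakly basic, oxophilic methylcerium reagent should add to the ketone and leave the neopentyl-type methyl ester alone, and the methyl should enter along the equatorial path from the α side because the axial path is blocked by the syn-axial C10 methyl, which sets C8 with the hydroxyl axial (8β) and C17 equatorial (8α).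

Step 6
Reactants: 7 7α,8β,9α-trihydroxy ester
Product: 8 7α,8β,9α,11-tetraol
Conditions: LiAlH4, THF, 0 °C to reflux; then H2O
Reagents that add atoms: none
Why: Hydride reduction of the hindered ester to the primary alcohol C11–OH; no stereocentre is touched.

Step 7
Reactants: 8 7α,8β,9α,11-tetraol
Product: 9 11-O-tosyl 7α,8β,9α-triol
Conditions: TsCl (1.1 equiv), Et3N, 4-(dimethylamino)pyridine (cat.), CH2Cl2, 0 °C
Reagents that add atoms: p-toluenesulfonyl chloride, Cc1ccc(cc1)S(Cl)(=O)=O
Why: Selective sulfonylation: the only primary hydroxyl should react ahead of the axial secondary 7-hydroxyl and the two tertiary hydroxyls.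

Step 8
Reactants: 9 11-O-tosyl 7α,8β,9α-triol; 10 3-methylbut-3-en-1-ol
Product: 12 labd-13(16)-ene-7α,8β,9α,15-tetraol (8α-CH3), via spiro-epoxide 11 (not isolated)
Conditions: 10 (6 equiv), n-BuLi (12 equiv), TMEDA, Et2O–hexane, 0 °C to rt; then 9 in THF, −78 to 0 °C; H2O
Reagents that add atoms: none
Why: Epoxide opening by an allyllithium: the symmetric allyl dianion of 10 first deprotonates the hydroxyls, the 9-alkoxide closes the 9α,11-epoxide by 3-exo displacement of the tosylate, and the allyl carbon opens it by SN2 at the C11 methylene, which forms C11–C12 and returns the 9α-hydroxyl untouched (an epoxide shifted to C8–C9 by Payne rearrangement would be fully substituted and inert).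

Step 9
Reactants: 12 labd-13(16)-ene-7α,8β,9α,15-tetraol
Product: 14 (13S)-9α,13-epoxylabdane-7α,8β,15,16-tetraol, via epoxy alcohol 13 (not isolated)
Conditions: Hf(Ot-Bu)4 (10 mol %), N,N'-dihydroxy-N,N'-bis(2,2-diphenylacetyl)cyclohexane-1,2-diamine (single enantiomer, 12 mol %), cumene hydroperoxide, 4 Å MS, toluene, 0 °C to rt; then camphor-10-sulfonic acid (cat.), CH2Cl2, 0 °C
Reagents that add atoms: cumene hydroperoxide, CC(C)(OO)c1ccccc1
Why: Hydroxyl-directed catalytic asymmetric epoxidation of a homoallylic alcohol bearing a 1,1-disubstituted alkene (hafnium bishydroxamate type): the primary 15-hydroxyl binds the metal and the ligand selects the alkene face to give the (13R)-epoxide, and acid then lets the 9α-hydroxyl open it at the tertiary carbon in 5-exo fashion with inversion, faster than 6-exo attack by the 8β-hydroxyl, so C13 becomes S and C16 keeps its oxygen.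

Step 10
Reactants: 14 (13S)-9α,13-epoxylabdane-7α,8β,15,16-tetraol
Product: 16 (13S)-9α,13-epoxy-7α,8β-dihydroxylabdan-15,16-olide, via lactol 15 (not isolated)
Conditions: TEMPO (2,2,6,6-tetramethylpiperidin-1-oxyl, 20 mol %), PhI(OAc)2 (2.5 equiv), CH2Cl2, rt
Reagents that add atoms: none
Why: Oxoammonium-mediated oxidative lactonisation of a 1,4-diol: the unhindered primary 15-hydroxyl should be oxidised ahead of the neopentyl 16-hydroxyl and the axial secondary 7-hydroxyl, the aldehyde is trapped by the 16-hydroxyl as the lactol and oxidised on, which puts the carbonyl on C15, and the trans-diaxial 7,8-diol cannot reach the cyclic iodane needed for glycol cleavage.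

Step 11
Reactants: 16 (13S)-9α,13-epoxy-7α,8β-dihydroxylabdan-15,16-olide
Product: 17 (5S,8R,9S,10S,13S)-9,13-epoxy-8-hydroxy-7-oxolabdan-15,16-olide
Conditions: Dess–Martin periodinane, CH2Cl2, rt
Reagents that add atoms: none
Why: Dess–Martin oxidation of the remaining secondary alcohol to the C7 ketone; the tertiary 8β-hydroxyl is inert and, C8 being fully substituted, the new ketone cannot enolise toward C8 or expel the C9 ether oxygen.

**Compound list**

1 | geranyl bromide, (E)-1-bromo-3,7-dimethylocta-2,6-diene | CC(C)=CCC/C(C)=C/CBr | starting material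
2 | methyl acetoacetate | COC(=O)CC(C)=O | starting material
3 | methyl (E)-7,11-dimethyl-3-oxododeca-6,10-dienoate | COC(=O)CC(=O)CC/C=C(\C)CCC=C(C)C | intermediate
4 | methyl (1R,4aS,8aS)-5,5,8a-trimethyl-2-oxodecahydronaphthalene-1-carboxylate (8-oxo, 9β-CO2Me, 5α-H, 10β-CH3) | CC1(C)CCC[C@@]2(C)[C@H]1CCC(=O)[C@@H]2C(=O)OC | intermediate
5 | 9α-hydroxy keto ester (4 with axial 9α-OH, ester 9β) | CC1(C)CCC[C@@]2(C)[C@H]1CCC(=O)[C@]2(O)C(=O)OC | intermediate
6 | 7α,9α-dihydroxy keto ester | CC1(C)CCC[C@@]2(C)[C@H]1C[C@@H](O)C(=O)[C@]2(O)C(=O)OC | intermediate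
7 | 7α,8β,9α-trihydroxy ester (8α-CH3) | CC1(C)CCC[C@@]2(C)[C@H]1C[C@@H](O)[C@](C)(O)[C@]2(O)C(=O)OC | intermediate
8 | 7α,8β,9α,11-tetraol (8α-CH3, 9β-CH2OH) | CC1(C)CCC[C@@]2(C)[C@H]1C[C@@H](O)[C@](C)(O)[C@]2(O)CO | intermediate
9 | 11-O-tosyl 7α,8β,9α-triol | CC1(C)CCC[C@@]2(C)[C@H]1C[C@@H](O)[C@](C)(O)[C@]2(O)COS(=O)(=O)c1ccc(C)cc1 | intermediate
10 | 3-methylbut-3-en-1-ol | CC(=C)CCO | starting material
11 | spiro-epoxide (9α,11-epoxy-7α,8β-diol) | CC1(C)CCC[C@@]2(C)[C@H]1C[C@@H](O)[C@](C)(O)[C@]21CO1 | intermediate (not isolated)
12 | labd-13(16)-ene-7α,8β,9α,15-tetraol (8α-CH3) | CC1(C)CCC[C@@]2(C)[C@H]1C[C@@H](O)[C@](C)(O)[C@]2(O)CCC(=C)CCO | intermediate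
13 | (13R)-13,16-epoxylabdane-7α,8β,9α,15-tetraol | CC1(C)CCC[C@@]2(C)[C@H]1C[C@@H](O)[C@](C)(O)[C@]2(O)CC[C@@]1(CCO)CO1 | intermediate (not isolated)
14 | (13S)-9α,13-epoxylabdane-7α,8β,15,16-tetraol | CC1(C)CCC[C@@]2(C)[C@H]1C[C@@H](O)[C@](C)(O)[C@]21CC[C@@](CO)(CCO)O1 | intermediate
15 | lactol, (13S)-9α,13:15,16-diepoxylabdane-7α,8β,15-triol (both C15 anomers) | CC1(C)CCC[C@@]2(C)[C@H]1C[C@@H](O)[C@](C)(O)[C@]21CC[C@]2(COC(O)C2)O1 | intermediate (not isolated)
16 | (13S)-9α,13-epoxy-7α,8β-dihydroxylabdan-15,16-olide | CC1(C)CCC[C@@]2(C)[C@H]1C[C@@H](O)[C@](C)(O)[C@]21CC[C@]2(COC(=O)C2)O1 | intermediate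
17 | (5S,8R,9S,10S,13S)-9,13-epoxy-8-hydroxy-7-oxolabdan-15,16-olide | CC1(C)CCC[C@@]2(C)[C@H]1CC(=O)[C@](C)(O)[C@]21CC[C@]2(COC(=O)C2)O1 | target

**Count and risks**

Total steps: 11. Longest linear sequence: 11 steps (from 1 and 2 to 17; 10 enters in step 8).

Step 2. The protonation may not distinguish the two alkene faces well enough, or the enol may capture the C10 cation through oxygen instead of carbon. Fallback from 3: SnCl4 in CH2Cl2 (0 °C to rt) performs the same bicyclisation without chiral control and gives 4 mixed with an equal amount of the mirror-image keto ester F1. Heating this racemate with (−)-menthol and 4-(dimethylamino)pyridine in toluene, with methanol distilled off, exchanges the ester through the acyl ketene. This gives the (−)-menthyl ester of the (1R,4aS,8aS) acid F2 and the (−)-menthyl ester of the mirror-image acid F3, which are separated by crystallisation or chromatography. Heating F2 with excess methanol and 4-(dimethylamino)pyridine in a sealed tube returns 4.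

Step 9. Face selection by the catalyst may be eroded by the other hydroxyls binding the metal, and part of the epoxide may be captured by the 8β-hydroxyl. Fallback from 12: mCPBA (NaHCO3, CH2Cl2) followed by camphor-10-sulfonic acid epoxidises without chiral control and gives, through 13 and the (13S)-epoxide F4, tetraol 14 together with the 13-epimeric spiro ether tetraol F5, which are separated. F5 is taken through the conditions of steps 10 and 11, via the 13-epimeric lactol F6 and the 13-epimeric lactone diol F7, to the 13-epimer of the target F8. Heating F8 with DBU in toluene opens the ether by retro-oxa-Michael reaction to the 9α-hydroxy butenolide F9 and lets the 9α-oxygen add back to either face of C13, so separation and recycling should funnel the material into 17.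

Step 8. Attack at the crowded C11 methylene may be slow, so that Payne migration of the epoxide toward C8 or oxetane formation from the 8-alkoxide takes over. Fallback from 9: NaH in THF closes epoxide 11, which is opened at the methylene by MgI2 in Et2O to the 11-iodo-7α,8β,9α-triol F10. A radical allylation (Keck type) with tributyl[2-(2-hydroxyethyl)prop-2-en-1-yl]stannane F11 (from the dianion of 10 and Bu3SnCl) and azobisisobutyronitrile in benzene at 80 °C then forms C11–C12 through the primary C11 radical, which is little affected by the crowding, and gives 12.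

**Further compounds**

F1 | step 2 | mirror-image bicyclic keto ester (enantiomer of 4, second half of the racemate) | CC1(C)CCC[C@]2(C)[C@@H]1CCC(=O)[C@H]2C(=O)OC
F2 | step 2 | (−)-menthyl (1R,4aS,8aS)-5,5,8a-trimethyl-2-oxodecahydronaphthalene-1-carboxylate | CC1(C)CCC[C@@]2(C)[C@H]1CCC(=O)[C@@H]2C(=O)O[C@@H]1C[C@H](C)CC[C@H]1C(C)C
F3 | step 2 | (−)-menthyl ester of the mirror-image acid | CC1(C)CCC[C@]2(C)[C@@H]1CCC(=O)[C@H]2C(=O)O[C@@H]1C[C@H](C)CC[C@H]1C(C)C
F4 | step 9 | (13S)-13,16-epoxylabdane-7α,8β,9α,15-tetraol | CC1(C)CCC[C@@]2(C)[C@H]1C[C@@H](O)[C@](C)(O)[C@]2(O)CC[C@]1(CCO)CO1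
F5 | step 9 | (13R)-9α,13-epoxylabdane-7α,8β,15,16-tetraol (13-epimer of 14) | CC1(C)CCC[C@@]2(C)[C@H]1C[C@@H](O)[C@](C)(O)[C@]21CC[C@](CO)(CCO)O1
F6 | step 9 | 13-epimeric lactol (13-epimer of 15) | CC1(C)CCC[C@@]2(C)[C@H]1C[C@@H](O)[C@](C)(O)[C@]21CC[C@@]2(COC(O)C2)O1
F7 | step 9 | (13R)-9α,13-epoxy-7α,8β-dihydroxylabdan-15,16-olide (13-epimer of 16) | CC1(C)CCC[C@@]2(C)[C@H]1C[C@@H](O)[C@](C)(O)[C@]21CC[C@@]2(COC(=O)C2)O1
F8 | step 9 | (13R)-9α,13-epoxy-8β-hydroxy-7-oxolabdan-15,16-olide (13-epimer of 17) | CC1(C)CCC[C@@]2(C)[C@H]1CC(=O)[C@](C)(O)[C@]21CC[C@@]2(COC(=O)C2)O1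
F9 | step 9 | 8β,9α-dihydroxy-7-oxolabd-13-en-15,16-olide (9α-hydroxy butenolide) | CC1(C)CCC[C@@]2(C)[C@H]1CC(=O)[C@](C)(O)[C@]2(O)CCC1=CC(=O)OC1
F10 | step 8 | 11-iodo-7α,8β,9α-triol | CC1(C)CCC[C@@]2(C)[C@H]1C[C@@H](O)[C@](C)(O)[C@]2(O)CI
F11 | step 8 | tributyl[2-(2-hydroxyethyl)prop-2-en-1-yl]stannane | CCCC[Sn](CCCC)(CCCC)CC(=C)CCO
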